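The route rests on cutting both C–CH3 bonds at the quaternary sp3 carbon of the trione ring (ring B, carbon 3, flanked by the two enolic carbons). Without these methyl groups ring B is an aromatic acetylphloroglucinol, so the precursor is a flat diarylmethane: 2,4,6-trihydroxyacetophenone joined through the CH2 bridge to the propanoyl-bearing benzene ring (ring A), whose two phenols are masked as benzyl ethers. Iodomethane and sodium methoxide then methylate ring-B carbon 3 twice; as the only hydrogen-bearing carbon of ring B, it becomes the quaternary centre and the ring is dearomatised in the same operation. Hydrogenolysis of the benzyl ethers finishes the synthesis.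

Key step: step 6

Ring numbering used below: ring A is the benzene ring, counted from the propanoyl-bearing carbon (carbon 1) to the hydroxyl-bearing carbon 2, the CH carbon 3, the methoxy-bearing carbon 4, the bridge-bearing carbon 5 and the hydroxyl-bearing carbon 6. Ring B is the trione ring, counted from the bridge-bearing carbon 1 to the enolic carbon 2, the CMe2 carbon 3, the enolic carbon 4, the acetyl-bearing carbon 5 and the ketone carbon 6.

Remark: the target has no stereocentre, and ring B of 14, 15 and F1 is drawn as one tautomer of an enolised β-triketone; all tautomers are treated as the same compound.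

Remark: in 11 the bridge sits on ring-B carbon 1 and the only ring hydrogen on ring-B carbon 3, so double methylation there gives exactly the substitution pattern of the target. The benzyl ethers on ring A are chosen because they tolerate the acid of step 5 and the methoxide of step 6 and leave under neutral conditions.

Step 1
Reactants: 1 flopropione; 2 dimethyl sulfate
Product: 3 1-(2,6-dihydroxy-4-methoxyphenyl)propan-1-one
Conditions: Me2SO4 (1.0 equiv), K2CO3 (1.0 equiv), acetone, rt to reflux
Reagents that add atoms: dimethyl sulfate, COS(=O)(=O)OC
Why: Williamson O-methylation: the hydroxyl para to the propanoyl group is the most acidic and the only one not tied up in a hydrogen bond to the carbonyl, so one equivalent of K2CO3 and dimethyl sulfate should methylate it in preference to the two chelated ortho hydroxyls.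

Step 2
Reactants: 3 1-(2,6-dihydroxy-4-methoxyphenyl)propan-1-one; 4 N,N-dimethylformamide
Product: 6 2,4-dihydroxy-6-methoxy-3-propanoylbenzaldehyde, via aryl iminium chloride 5 (not isolated)
Conditions: POCl3 (1.5 equiv), DMF (3 equiv), EtOAc, 0 °C to rt; then H2O, 50 °C
Reagents that add atoms: N,N-dimethylformamide, CN(C)C=O; water, O
Why: Vilsmeier–Haack formylation: the two free ring carbons of 3 are equivalent and activated by three oxygen substituents, the iminium group of 5 deactivates the ring against a second attack, and aqueous hydrolysis of 5 releases the aldehyde.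

Step 3
Reactants: 6 2,4-dihydroxy-6-methoxy-3-propanoylbenzaldehyde; 7 benzyl bromide
Product: 8 2,4-bis(benzyloxy)-6-methoxy-3-propanoylbenzaldehyde
Conditions: BnBr (2.5 equiv), K2CO3 (3 equiv), DMF, 60 °C
Reagents that add atoms: benzyl bromide, BrCc1ccccc1
Why: Williamson ether synthesis: K2CO3 in DMF opens both carbonyl chelates, the phenoxides react at oxygen because the doubly acylated ring is a poor carbon nucleophile, and neither carbonyl group has a reactive partner under these conditions.

Step 4
Reactants: 8 2,4-bis(benzyloxy)-6-methoxy-3-propanoylbenzaldehyde
Product: 9 1-[2,6-bis(benzyloxy)-3-(hydroxymethyl)-4-methoxyphenyl]propan-1-one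
Conditions: NaBH4 (0.6 equiv), THF/MeOH, 0 °C; aq. NaHCO3 work-up
Reagents that add atoms: none
Why: Chemoselective NaBH4 reduction: the aldehyde is far more electrophilic than the propanoyl ketone, which is twisted out of conjugation and shielded by two ortho benzyloxy groups, so brief treatment at 0 °C should reduce only the formyl group.

Step 5
Reactants: 9 1-[2,6-bis(benzyloxy)-3-(hydroxymethyl)-4-methoxyphenyl]propan-1-one; 10 2,4,6-trihydroxyacetophenone (3 equiv)
Product: 11 1-[3-(3-acetyl-2,4,6-trihydroxybenzyl)-2,6-bis(benzyloxy)-4-methoxyphenyl]propan-1-one
Conditions: p-TsOH·H2O (10 mol%), 1,4-dioxane, rt to 40 °C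
Reagents that add atoms: none
Why: Friedel–Crafts benzylation with a benzylic alcohol: the acid ionises 9, with loss of water, to a cation stabilised by two ortho and one para alkoxy group, which is captured by one of the two equivalent free ring carbons of 10; the excess of 10 limits double benzylation and the catalytic acid at mild temperature should leave the benzyl ethers intact.

Step 6
Reactants: 11 1-[3-(3-acetyl-2,4,6-trihydroxybenzyl)-2,6-bis(benzyloxy)-4-methoxyphenyl]propan-1-one; 12 iodomethane
Product: 14 2-acetyl-6-{[2,4-bis(benzyloxy)-6-methoxy-3-propanoylphenyl]methyl}-3,5-dihydroxy-4,4-dimethylcyclohexa-2,5-dien-1-one, via monomethylated diarylmethane 13 (not isolated)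
Conditions: NaOMe (3.5 equiv), MeI (2.2 equiv, in portions), MeOH/THF, 0 °C to rt; then aq. HCl
Reagents that add atoms: iodomethane, CI
Why: Sodium methoxide turns ring B of 11 into a hydrogen-bonded phenoxide that attacks iodomethane through ring-B carbon 3, the carbon ortho to the oxygens on ring-B carbons 2 and 4 and para to that on carbon 6 (SN2 C-alkylation of an ambident phenoxide), and tautomerisation restores the aromatic ring in 13. A second deprotonation and a second SN2 attack from the same carbon give a cross-conjugated dienone that has no hydrogen left on that carbon and so stays dearomatised; acidification delivers it as the enolised triketone 14, the di-O-benzyl ether of the target. The closest known reaction type is the alkylative dearomatisation of acylphloroglucinols with iodomethane and sodium methoxide, which gives acylfilicinic acids. No ring is closed and no stereocentre is created, because the new quaternary carbon carries two identical methyl groups. The step needs carbon over oxygen alkylation, secured by the protic medium and the soft electrophile, and attack from ring-B carbon 3 instead of carbon 1 in the second methylation, secured by the bulky arylmethyl group on carbon 1 with its two ortho alkoxy substituents. Ring A stays untouched because its phenols are benzyl ethers, and a third methylation at ring-B carbon 1 is held back by dosing iodomethane close to two equivalents and by the low nucleophilicity of the vinylogous-acid anion of 14.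

Step 7
Reactants: 14 2-acetyl-6-{[2,4-bis(benzyloxy)-6-methoxy-3-propanoylphenyl]methyl}-3,5-dihydroxy-4,4-dimethylcyclohexa-2,5-dien-1-one
Product: 15 2-acetyl-6-[(2,4-dihydroxy-6-methoxy-3-propanoylphenyl)methyl]-3,5-dihydroxy-4,4-dimethylcyclohexa-2,5-dien-1-one (target)
Conditions: H2 (1 atm), 10% Pd/C, EtOAc, rt
Reagents that add atoms: none
Why: Catalytic hydrogenolysis of aryl benzyl ethers: the benzylic C–O bonds are cleaved under neutral conditions at room temperature, under which the diarylmethane bridge, the hydrogen-bonded aryl ketone, the methyl ether and the fully substituted enolised triketone should not be reduced.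

Compound list
1 | flopropione, 1-(2,4,6-trihydroxyphenyl)propan-1-one | CCC(=O)c1c(O)cc(O)cc1O | starting material
2 | dimethyl sulfate | COS(=O)(=O)OC | starting material
3 | 1-(2,6-dihydroxy-4-methoxyphenyl)propan-1-one | CCC(=O)c1c(O)cc(OC)cc1O | intermediate
4 | N,N-dimethylformamide | CN(C)C=O | starting material
5 | [(2,4-dihydroxy-6-methoxy-3-propanoylphenyl)methylidene]dimethylammonium chloride (not isolated) | CCC(=O)c1c(O)cc(OC)c(C=[N+](C)C)c1O.[Cl-] | intermediate
6 | 2,4-dihydroxy-6-methoxy-3-propanoylbenzaldehyde | CCC(=O)c1c(O)cc(OC)c(C=O)c1O | intermediate
7 | benzyl bromide | BrCc1ccccc1 | starting material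
8 | 2,4-bis(benzyloxy)-6-methoxy-3-propanoylbenzaldehyde | CCC(=O)c1c(OCc2ccccc2)cc(OC)c(C=O)c1OCc1ccccc1 | intermediate
9 | 1-[2,6-bis(benzyloxy)-3-(hydroxymethyl)-4-methoxyphenyl]propan-1-one | CCC(=O)c1c(OCc2ccccc2)cc(OC)c(CO)c1OCc1ccccc1 | intermediate
10 | 2,4,6-trihydroxyacetophenone | CC(=O)c1c(O)cc(O)cc1O | starting material
11 | 1-[3-(3-acetyl-2,4,6-trihydroxybenzyl)-2,6-bis(benzyloxy)-4-methoxyphenyl]propan-1-one | CCC(=O)c1c(OCc2ccccc2)cc(OC)c(Cc2c(O)cc(O)c(C(C)=O)c2O)c1OCc1ccccc1 | intermediate
12 | iodomethane | CI | starting material
13 | 1-[3-(3-acetyl-2,4,6-trihydroxy-5-methylbenzyl)-2,6-bis(benzyloxy)-4-methoxyphenyl]propan-1-one (not isolated) | CCC(=O)c1c(OCc2ccccc2)cc(OC)c(Cc2c(O)c(C)c(O)c(C(C)=O)c2O)c1OCc1ccccc1 | intermediate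
14 | 2-acetyl-6-{[2,4-bis(benzyloxy)-6-methoxy-3-propanoylphenyl]methyl}-3,5-dihydroxy-4,4-dimethylcyclohexa-2,5-dien-1-one | CCC(=O)c1c(OCc2ccccc2)cc(OC)c(CC2=C(O)C(C)(C)C(O)=C(C(C)=O)C2=O)c1OCc1ccccc1 | intermediate
15 | 2-acetyl-6-[(2,4-dihydroxy-6-methoxy-3-propanoylphenyl)methyl]-3,5-dihydroxy-4,4-dimethylcyclohexa-2,5-dien-1-one | CCC(=O)c1c(O)cc(OC)c(CC2=C(O)C(C)(C)C(O)=C(C(C)=O)C2=O)c1O | target

Total steps: 7. Longest linear sequence: 7 steps (1 → 3 → 6 → 8 → 9 → 11 → 14 → 15); 10 enters at step 5.

Steps most likely to fail

1. Step 6. What may go wrong: loss of site control in the second methylation (attack from the bridge-bearing ring-B carbon or from oxygen), or a third methylation, leading to isomers that are hard to separate. Fallback: the order of events is reversed so that the nucleophile of the bridge-forming step has only one free carbon. Setting out from 10, double C-methylation (MeI, NaOMe, MeOH, iodomethane dosed close to two equivalents) should give acetylfilicinic acid F1 (2-acetyl-3,5-dihydroxy-4,4-dimethylcyclohexa-2,5-dien-1-one). Its single remaining ring CH is then benzylated with alcohol 9 (p-TsOH·H2O cat., 1,4-dioxane), an acid-catalysed benzylation of a cyclic 1,3-dicarbonyl compound by a stabilised benzylic cation, and the route is rejoined at 14.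

2. Step 5. What may go wrong: under acid the stabilised benzyl cation may add twice to the phloroglucinol ring or be transferred off the product again, and the benzyl ethers may be partly lost. Fallback: the bridge bond is made under basic conditions instead. Setting out from 9, PBr3 (CH2Cl2, 0 °C) should give 1-[2,6-bis(benzyloxy)-3-(bromomethyl)-4-methoxyphenyl]propan-1-one F2. It is used crude to C-benzylate an excess of 10 (DBU, THF, 0 °C to rt; C-alkylation of an acylphloroglucinol anion with an activated halide), coming back to the route at 11.

3. Step 1. What may go wrong: methylation may not stop cleanly at the para hydroxyl, so that mixtures of mono- and di-O-methyl ethers result. Fallback: selectivity is moved from ether formation to ether cleavage. Setting out from 1, exhaustive methylation (Me2SO4 in excess, K2CO3, acetone, reflux) should give 1-(2,4,6-trimethoxyphenyl)propan-1-one F3. AlCl3 (excess, chlorobenzene, 80 °C; then aqueous work-up) should then remove only the two methoxy groups ortho to the ketone, one after the other, by chelation-assisted cleavage, which returns to the route at 3.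

Further compounds
F1 | step 6 | 2-acetyl-3,5-dihydroxy-4,4-dimethylcyclohexa-2,5-dien-1-one (acetylfilicinic acid) | CC(=O)C1=C(O)C(C)(C)C(O)=CC1=O
F2 | step 5 | 1-[2,6-bis(benzyloxy)-3-(bromomethyl)-4-methoxyphenyl]propan-1-one | CCC(=O)c1c(OCc2ccccc2)cc(OC)c(CBr)c1OCc1ccccc1
F3 | step 1 | 1-(2,4,6-trimethoxyphenyl)propan-1-one | CCC(=O)c1c(OC)cc(OC)cc1OC
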